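**Retrosynthetic overview**

- Target ⇐ desilylation ⇐ inverting senecioylation at C4 ⇐ hydroxyl-directed epoxidation of C5=C6 ⇐ reagent-controlled reduction of the C4 dienone ⇐ allylic oxidation of the C4 methylene of an eleven-membered triene.
- Feature used: with the carbocycle numbered C1 (quaternary) to C11, the oxirane sits on C5–C6 and its parent alkene is an E-trisubstituted C5=C6 bond, while C4 lies between C2=C3 and C5=C6 (doubly allylic). The ring is therefore cut at C5=C6 into a C5 methyl ketone and a C6 aldehyde (McMurry coupling), and the C4 oxygen is added only after ring closure.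
- Seco keto aldehyde ⇐ Horner–Wadsworth–Emmons olefination at C9=C10 (ring-cis), cross-metathesis/methylenation for the side-chain diene, and a Johnson–Claisen rearrangement that sets quaternary C1 and E-C2=C3 in one operation.
- Claisen substrate ⇐ CBS reduction of an enone made from an E-vinyl iodide (carboalumination of pent-1-en-4-yne) and a Weinreb amide from methyl (R)-3-hydroxybutanoate.
- Ring order: eleven-membered carbocycle first (step 16), oxirane last (step 20).

Key step: step 16

Assumption: the silyloxy stereocenter carried from 1 is a spectator that is erased in step 15 (either enantiomer of the hydroxy ester would serve), and ring positions are numbered C1 to C11 as in the overview.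

**Route**

Step 1
Reactants: 1 methyl (R)-3-hydroxybutanoate
Product: 2 methyl (R)-3-[(tert-butyldimethylsilyl)oxy]butanoate
Conditions: TBSCl, imidazole, DMF, rt
Reagents that add atoms: tert-butyl(chloro)dimethylsilane, CC(C)(C)[Si](C)(C)Cl
Why: Imidazole-promoted silyl ether formation on a secondary alcohol proceeds without touching the stereocenter.

Step 2
Reactants: 2 methyl (R)-3-[(tert-butyldimethylsilyl)oxy]butanoate
Product: 3 (R)-3-[(tert-butyldimethylsilyl)oxy]-N-methoxy-N-methylbutanamide
Conditions: MeNH(OMe)·HCl, i-PrMgCl, THF, −20 to 0 °C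
Reagents that add atoms: N,O-dimethylhydroxylamine hydrochloride, CNOC.Cl
Why: Weinreb amide formation by aminolysis of the ester with the magnesium amide is mild enough to leave the β-silyloxy group and its stereocenter intact.

Step 3
Reactants: 4 pent-1-en-4-yne
Product: 6 (E)-1-iodo-2-methylpenta-1,4-diene, via alkenylalane 5 (not isolated)
Conditions: AlMe3, Cp2ZrCl2 (20 mol %), CH2Cl2, 0 °C to rt; then I2, THF, −30 to 0 °C
Reagents that add atoms: trimethylaluminium, C[Al](C)C; iodine, II
Why: Negishi zirconium-catalysed carboalumination adds methyl and aluminium syn across the terminal alkyne only, and iodinolysis with retention gives the E iodide in which iodine is cis to the new methyl group.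

Step 4
Reactants: 6 (E)-1-iodo-2-methylpenta-1,4-diene; 3 (R)-3-[(tert-butyldimethylsilyl)oxy]-N-methoxy-N-methylbutanamide
Product: 8 (2R,5E)-2-[(tert-butyldimethylsilyl)oxy]-6-methylnona-5,8-dien-4-one, via vinyllithium 7 (not isolated)
Conditions: t-BuLi (2 equiv), Et2O, −78 °C; then 3, −78 to −20 °C; aq. NH4Cl
Reagents that add atoms: none
Why: Iodine–lithium exchange retains the alkene geometry and acylation of the vinyllithium by the Weinreb amide stops at the chelated tetrahedral adduct, so the enone appears only on work-up.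

Step 5
Reactants: 8 (2R,5E)-2-[(tert-butyldimethylsilyl)oxy]-6-methylnona-5,8-dien-4-one
Product: 9 (2R,4S,5E)-2-[(tert-butyldimethylsilyl)oxy]-6-methylnona-5,8-dien-4-ol
Conditions: (R)-2-methyl-CBS-oxazaborolidine (0.5 equiv), catecholborane, toluene, −78 °C; aq. NaOH work-up
Reagents that add atoms: none
Why: Corey–Bakshi–Shibata reduction treats the alkenyl arm as the large group, so the (R)-oxazaborolidine should give the 4S carbinol by 1,2-hydride delivery, and catecholborane at low temperature leaves the terminal alkene unhydroborated.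

Step 6
Reactants: 9 (2R,4S,5E)-2-[(tert-butyldimethylsilyl)oxy]-6-methylnona-5,8-dien-4-ol
Product: 11 ethyl (3S,4E,7R)-7-[(tert-butyldimethylsilyl)oxy]-3-methyl-3-(prop-2-en-1-yl)oct-4-enoate, via ketene acetal 10 (not isolated)
Conditions: MeC(OEt)3 (excess), EtCO2H (cat.), xylene, 140 °C, EtOH distilled off
Reagents that add atoms: triethyl orthoacetate, CC(OCC)(OCC)OCC
Why: Johnson–Claisen rearrangement through a chair transition state with the carbinol side chain equatorial forms the new C–C bond on the face from which the C–O bond departs, which transfers the 4S carbinol chirality to the quaternary carbon (future C1, S) and creates the E-C2=C3 alkene.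

Step 7
Reactants: 11 ethyl (3S,4E,7R)-7-[(tert-butyldimethylsilyl)oxy]-3-methyl-3-(prop-2-en-1-yl)oct-4-enoate; 12 methyl vinyl ketone
Product: 13 ethyl (3S,4E,7R)-7-[(tert-butyldimethylsilyl)oxy]-3-methyl-3-[(2E)-4-oxopent-2-en-1-yl]oct-4-enoate
Conditions: second-generation Grubbs catalyst (5 mol %), CH2Cl2, 40 °C
Reagents that add atoms: none
Why: Olefin cross-metathesis between the terminal allyl group and the enone partner is E-selective, and the internal alkene flanked by the quaternary carbon is too hindered to take part.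

Step 8
Reactants: 13 ethyl (3S,4E,7R)-7-[(tert-butyldimethylsilyl)oxy]-3-methyl-3-[(2E)-4-oxopent-2-en-1-yl]oct-4-enoate
Product: 14 ethyl (3S,4E,7R)-7-[(tert-butyldimethylsilyl)oxy]-3-methyl-3-[(2E)-4-methylpenta-2,4-dien-1-yl]oct-4-enoate
Conditions: Ph3PCH3Br, KHMDS, THF, −78 to 0 °C
Reagents that add atoms: methyltriphenylphosphonium bromide, C[P+](c1ccccc1)(c1ccccc1)c1ccccc1.[Br-]
Why: Wittig methylenation adds 1,2 to the methyl ketone to give the 2-methyl-1,3-diene, and the ethyl ester is not attacked by the ylide at this temperature.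

Step 9
Reactants: 14 ethyl (3S,4E,7R)-7-[(tert-butyldimethylsilyl)oxy]-3-methyl-3-[(2E)-4-methylpenta-2,4-dien-1-yl]oct-4-enoate
Product: 15 (3S,4E,7R)-7-[(tert-butyldimethylsilyl)oxy]-3-methyl-3-[(2E)-4-methylpenta-2,4-dien-1-yl]oct-4-enal
Conditions: DIBAL-H (1.1 equiv), CH2Cl2, −78 °C; MeOH, aq. potassium sodium tartrate
Reagents that add atoms: none
Why: Partial reduction of the hindered ester with DIBAL-H stops at the aluminium hemiacetal at −78 °C, which gives the aldehyde (future C10) on work-up.

Step 10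
Reactants: 16 triethyl phosphonoacetate; 17 (3-bromopropoxy)(tert-butyl)dimethylsilane
Product: 18 ethyl 5-[(tert-butyldimethylsilyl)oxy]-2-(diethoxyphosphoryl)pentanoate (racemic)
Conditions: NaH, THF–DMF, 0 °C then 60 °C, 16 in excess
Reagents that add atoms: none
Why: SN2 C-alkylation of the sodium phosphonoacetate with the primary bromide installs C8, C7 and the protected C6 oxygen, and excess phosphonoacetate suppresses dialkylation.

Step 11
Reactants: 15 (3S,4E,7R)-7-[(tert-butyldimethylsilyl)oxy]-3-methyl-3-[(2E)-4-methylpenta-2,4-dien-1-yl]oct-4-enal; 18 ethyl 5-[(tert-butyldimethylsilyl)oxy]-2-(diethoxyphosphoryl)pentanoate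
Product: 19 ethyl (2E,5S,6E,9R)-9-[(tert-butyldimethylsilyl)oxy]-2-{3-[(tert-butyldimethylsilyl)oxy]propyl}-5-methyl-5-[(2E)-4-methylpenta-2,4-dien-1-yl]deca-2,6-dienoate
Conditions: NaH, THF, 0 °C to rt
Reagents that add atoms: none
Why: Horner–Wadsworth–Emmons olefination under equilibrating conditions places the ester trans to the C11 chain, so C8 and C11 end cis as the ring-cis C9=C10 geometry requires.

Step 12
Reactants: 19 ethyl (2E,5S,6E,9R)-9-[(tert-butyldimethylsilyl)oxy]-2-{3-[(tert-butyldimethylsilyl)oxy]propyl}-5-methyl-5-[(2E)-4-methylpenta-2,4-dien-1-yl]deca-2,6-dienoate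
Product: 20 (2E,5S,6E,9R)-9-[(tert-butyldimethylsilyl)oxy]-2-{3-[(tert-butyldimethylsilyl)oxy]propyl}-5-methyl-5-[(2E)-4-methylpenta-2,4-dien-1-yl]deca-2,6-dien-1-ol
Conditions: DIBAL-H (2.5 equiv), CH2Cl2, −78 °C; aq. potassium sodium tartrate
Reagents that add atoms: none
Why: DIBAL-H reduces the enoate 1,2 to the primary allylic alcohol without touching the alkenes or silyl ethers.

Step 13
Reactants: 20 (2E,5S,6E,9R)-9-[(tert-butyldimethylsilyl)oxy]-2-{3-[(tert-butyldimethylsilyl)oxy]propyl}-5-methyl-5-[(2E)-4-methylpenta-2,4-dien-1-yl]deca-2,6-dien-1-ol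
Product: 21 (4E,7S,8E,11R)-1,11-bis[(tert-butyldimethylsilyl)oxy]-4-{[(tert-butyldiphenylsilyl)oxy]methyl}-7-methyl-7-[(2E)-4-methylpenta-2,4-dien-1-yl]dodeca-4,8-diene
Conditions: TBDPSCl, imidazole, CH2Cl2, rt
Reagents that add atoms: tert-butyl(chloro)diphenylsilane, CC(C)(C)[Si](Cl)(c1ccccc1)c1ccccc1
Why: Silylation of the primary allylic alcohol with the bulkier diphenylsilyl group gives an ether that survives the acid methanolysis of the next step and the later oxidations.

Step 14
Reactants: 21 (4E,7S,8E,11R)-1,11-bis[(tert-butyldimethylsilyl)oxy]-4-{[(tert-butyldiphenylsilyl)oxy]methyl}-7-methyl-7-[(2E)-4-methylpenta-2,4-dien-1-yl]dodeca-4,8-diene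
Product: 22 (4E,7S,8E,11R)-4-{[(tert-butyldiphenylsilyl)oxy]methyl}-7-methyl-7-[(2E)-4-methylpenta-2,4-dien-1-yl]dodeca-4,8-diene-1,11-diol
Conditions: CSA (cat.), MeOH–CH2Cl2, 0 °C to rt
Reagents that add atoms: none
Why: Acid-catalysed methanolysis cleaves the two tert-butyldimethylsilyl ethers far faster than the tert-butyldiphenylsilyl ether, freeing only the C6 and C5 hydroxyls.

Step 15
Reactants: 22 (4E,7S,8E,11R)-4-{[(tert-butyldiphenylsilyl)oxy]methyl}-7-methyl-7-[(2E)-4-methylpenta-2,4-dien-1-yl]dodeca-4,8-diene-1,11-diol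
Product: 23 (4E,7S,8E)-4-{[(tert-butyldiphenylsilyl)oxy]methyl}-7-methyl-7-[(2E)-4-methylpenta-2,4-dien-1-yl]-11-oxododeca-4,8-dienal
Conditions: Dess–Martin periodinane, NaHCO3, CH2Cl2, 0 °C to rt; used at once
Reagents that add atoms: none
Why: Buffered Dess–Martin oxidation converts the primary and secondary alcohols into the C6 aldehyde and the C5 methyl ketone without acid or base, so C2=C3 stays out of conjugation with the ketone.

Step 16
Reactants: 23 (4E,7S,8E)-4-{[(tert-butyldiphenylsilyl)oxy]methyl}-7-methyl-7-[(2E)-4-methylpenta-2,4-dien-1-yl]-11-oxododeca-4,8-dienal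
Product: 25 (1S,2E,5E,9E)-9-{[(tert-butyldiphenylsilyl)oxy]methyl}-1,5-dimethyl-1-[(2E)-4-methylpenta-2,4-dien-1-yl]cycloundeca-2,5,9-triene (overview numbering), via titanium pinacolate 24 (not isolated)
Conditions: TiCl3(DME)1.5, Zn–Cu couple, DME, reflux; 23 added by syringe pump over 30 h (final 2 mM)
Reagents that add atoms: none
Why: Low-valent titanium made from TiCl3 and the Zn–Cu couple transfers single electrons to both carbonyls, the two surface-bound ketyls couple to the titanium pinacolate 24 (new C5–C6 bond), and the titanium then removes both oxygens to release the C5=C6 alkene. The closest known reaction type is the McMurry keto-aldehyde macrocyclization that gives eleven- to fifteen-membered terpene polyenes. The eleven-membered carbocycle is closed by intramolecular carbon–carbon coupling of the two chain termini held on the metal surface, and slow addition keeps free dicarbonyl so dilute that cyclization outruns dimerization. No stereocenter is formed; the alkene geometry is decided at the deoxygenation stage, where the ring already containing E-C2=C3 and ring-cis C9=C10 should accommodate the ring-trans (E) C5=C6 bond with less strain, and any Z isomer would be removed by chromatography. Chemoselectivity rests on the absence of any other reducible group: the silyl ether, the isolated alkenes and the diene are inert, and there is no C4 oxygen to be lost. The skipped ketone meets the Lewis-acidic medium only at very low stationary concentration, which limits migration of C2=C3 into conjugation before coupling.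

Step 17
Reactants: 25 (1S,2E,5E,9E)-9-{[(tert-butyldiphenylsilyl)oxy]methyl}-1,5-dimethyl-1-[(2E)-4-methylpenta-2,4-dien-1-yl]cycloundeca-2,5,9-triene
Product: 26 (1S,2E,5E,9E)-9-{[(tert-butyldiphenylsilyl)oxy]methyl}-1,5-dimethyl-1-[(2E)-4-methylpenta-2,4-dien-1-yl]cycloundeca-2,5,9-trien-4-ol (both C4 epimers)
Conditions: SeO2 (0.5 equiv), t-BuOOH, CH2Cl2, 0 °C to rt
Reagents that add atoms: selenium dioxide, O=[Se]=O; tert-butyl hydroperoxide, CC(C)(C)OO
Why: Selenium dioxide allylic oxidation (ene reaction then [2,3]-sigmatropic shift, which returns oxygen to the carbon that lost hydrogen) should select C4 because it is the CH2 on the more substituted end of C5=C6, lies trans to the C7 chain and is doubly allylic, whereas C9=C10 is deactivated by its allylic silyloxy group; both C4 epimers and any ketone formed converge in step 18.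

Step 18
Reactants: 26 (1S,2E,5E,9E)-9-{[(tert-butyldiphenylsilyl)oxy]methyl}-1,5-dimethyl-1-[(2E)-4-methylpenta-2,4-dien-1-yl]cycloundeca-2,5,9-trien-4-ol
Product: 27 (1S,2E,5E,9E)-9-{[(tert-butyldiphenylsilyl)oxy]methyl}-1,5-dimethyl-1-[(2E)-4-methylpenta-2,4-dien-1-yl]cycloundeca-2,5,9-trien-4-one
Conditions: Dess–Martin periodinane, NaHCO3, CH2Cl2, 0 °C
Reagents that add atoms: none
Why: Dess–Martin oxidation of the bis-allylic alcohol gives the cross-conjugated dienone and erases the uncontrolled C4 configuration.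

Step 19
Reactants: 27 (1S,2E,5E,9E)-9-{[(tert-butyldiphenylsilyl)oxy]methyl}-1,5-dimethyl-1-[(2E)-4-methylpenta-2,4-dien-1-yl]cycloundeca-2,5,9-trien-4-one
Product: 28 (1S,2E,4S,5E,9E)-9-{[(tert-butyldiphenylsilyl)oxy]methyl}-1,5-dimethyl-1-[(2E)-4-methylpenta-2,4-dien-1-yl]cycloundeca-2,5,9-trien-4-ol
Conditions: (R)-2-methyl-CBS-oxazaborolidine (1 equiv), catecholborane, toluene, −78 to −40 °C
Reagents that add atoms: none
Why: Corey–Bakshi–Shibata reduction should treat the α-methylated C5 alkenyl arm as the large group and the unbranched C3 arm as the small one, so the (R)-catalyst gives the 4S alcohol by 1,2-reduction, the epimer needed to direct the epoxidation.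

Step 20
Reactants: 28 (1S,2E,4S,5E,9E)-9-{[(tert-butyldiphenylsilyl)oxy]methyl}-1,5-dimethyl-1-[(2E)-4-methylpenta-2,4-dien-1-yl]cycloundeca-2,5,9-trien-4-ol
Product: 29 4S epoxy alcohol, the 5,6-epoxide of 28 with the oxirane configured as in the target and the C4 carbinol epimeric to the target
Conditions: VO(acac)2 (5 mol %), t-BuOOH, CH2Cl2, 0 °C
Reagents that add atoms: tert-butyl hydroperoxide, CC(C)(C)OO
Why: Vanadium-catalysed hydroxyl-directed epoxidation prefers the more electron-rich trisubstituted C5=C6 over C2=C3, and the 1,2-allylic strain from the C5 methyl places the carbinol hydrogen beside that methyl so that oxygen is delivered syn to the hydroxyl on the outer face, giving the erythro epoxy alcohol whose C5 and C6 configurations are those of the target.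

Step 21
Reactants: 29 4S epoxy alcohol; 30 3-methylbut-2-enoic acid
Product: 31 O-tert-butyldiphenylsilyl derivative of the target
Conditions: PPh3, DIAD, toluene, 0 °C to rt
Reagents that add atoms: none
Why: Mitsunobu esterification displaces the activated allylic oxyphosphonium by the carboxylate with SN2 inversion, turning the 4S erythro alcohol into the 4R ester of the target, while attack at C2 with allylic shift is blocked by the adjacent quaternary C1.

Step 22
Reactants: 31 O-tert-butyldiphenylsilyl derivative of the target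
Product: 32 target
Conditions: TBAF, AcOH, THF, 0 °C to rt
Reagents that add atoms: none
Why: Fluoride cleaves the primary silyl ether, and the acetic acid buffer keeps the medium from causing acyl migration, ester cleavage or epoxide opening.

**Compound list**

1 | methyl (R)-3-hydroxybutanoate | C[C@@H](O)CC(=O)OC | starting material
2 | methyl (R)-3-[(tert-butyldimethylsilyl)oxy]butanoate | C[C@@H](O[Si](C)(C)C(C)(C)C)CC(=O)OC | intermediate
3 | (R)-3-[(tert-butyldimethylsilyl)oxy]-N-methoxy-N-methylbutanamide | C[C@@H](O[Si](C)(C)C(C)(C)C)CC(=O)N(C)OC | intermediate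
4 | pent-1-en-4-yne | C=CCC#C | starting material
5 | (E)-dimethyl(2-methylpenta-1,4-dien-1-yl)alane, not isolated | C=CC/C(C)=C/[Al](C)C | intermediate
6 | (E)-1-iodo-2-methylpenta-1,4-diene | C=CC/C(C)=C/I | intermediate
7 | (E)-(2-methylpenta-1,4-dien-1-yl)lithium, not isolated | C=CC/C(C)=C/[Li] | intermediate
8 | (2R,5E)-2-[(tert-butyldimethylsilyl)oxy]-6-methylnona-5,8-dien-4-one | C[C@@H](O[Si](C)(C)C(C)(C)C)CC(=O)/C=C(C)/CC=C | intermediate
9 | (2R,4S,5E)-2-[(tert-butyldimethylsilyl)oxy]-6-methylnona-5,8-dien-4-ol | C[C@@H](O[Si](C)(C)C(C)(C)C)C[C@H](O)/C=C(C)/CC=C | intermediate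
10 | mixed ketene acetal of 9 (1-ethoxyvinyl ether), not isolated | C[C@@H](O[Si](C)(C)C(C)(C)C)C[C@H](OC(=C)OCC)/C=C(C)/CC=C | intermediate
11 | ethyl (3S,4E,7R)-7-[(tert-butyldimethylsilyl)oxy]-3-methyl-3-(prop-2-en-1-yl)oct-4-enoate | C=CC[C@](C)(/C=C/C[C@@H](C)O[Si](C)(C)C(C)(C)C)CC(=O)OCC | intermediate
12 | methyl vinyl ketone | C=CC(C)=O | starting material
13 | ethyl (3S,4E,7R)-7-[(tert-butyldimethylsilyl)oxy]-3-methyl-3-[(2E)-4-oxopent-2-en-1-yl]oct-4-enoate | CC(=O)/C=C/C[C@](C)(/C=C/C[C@@H](C)O[Si](C)(C)C(C)(C)C)CC(=O)OCC | intermediate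
14 | ethyl (3S,4E,7R)-7-[(tert-butyldimethylsilyl)oxy]-3-methyl-3-[(2E)-4-methylpenta-2,4-dien-1-yl]oct-4-enoate | C=C(C)/C=C/C[C@](C)(/C=C/C[C@@H](C)O[Si](C)(C)C(C)(C)C)CC(=O)OCC | intermediate
15 | (3S,4E,7R)-7-[(tert-butyldimethylsilyl)oxy]-3-methyl-3-[(2E)-4-methylpenta-2,4-dien-1-yl]oct-4-enal | C=C(C)/C=C/C[C@](C)(/C=C/C[C@@H](C)O[Si](C)(C)C(C)(C)C)CC=O | intermediate
16 | triethyl phosphonoacetate | CCOC(=O)CP(=O)(OCC)OCC | starting material
17 | (3-bromopropoxy)(tert-butyl)dimethylsilane | CC(C)(C)[Si](C)(C)OCCCBr | starting material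
18 | ethyl 5-[(tert-butyldimethylsilyl)oxy]-2-(diethoxyphosphoryl)pentanoate (racemic) | CCOC(=O)C(CCCO[Si](C)(C)C(C)(C)C)P(=O)(OCC)OCC | intermediate
19 | ethyl (2E,5S,6E,9R)-9-[(tert-butyldimethylsilyl)oxy]-2-{3-[(tert-butyldimethylsilyl)oxy]propyl}-5-methyl-5-[(2E)-4-methylpenta-2,4-dien-1-yl]deca-2,6-dienoate | C=C(C)/C=C/C[C@](C)(/C=C/C[C@@H](C)O[Si](C)(C)C(C)(C)C)C/C=C(C(=O)OCC)\CCCO[Si](C)(C)C(C)(C)C | intermediate
20 | (2E,5S,6E,9R)-9-[(tert-butyldimethylsilyl)oxy]-2-{3-[(tert-butyldimethylsilyl)oxy]propyl}-5-methyl-5-[(2E)-4-methylpenta-2,4-dien-1-yl]deca-2,6-dien-1-ol | C=C(C)/C=C/C[C@](C)(/C=C/C[C@@H](C)O[Si](C)(C)C(C)(C)C)C/C=C(CO)\CCCO[Si](C)(C)C(C)(C)C | intermediate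
21 | (4E,7S,8E,11R)-1,11-bis[(tert-butyldimethylsilyl)oxy]-4-{[(tert-butyldiphenylsilyl)oxy]methyl}-7-methyl-7-[(2E)-4-methylpenta-2,4-dien-1-yl]dodeca-4,8-diene | C=C(C)/C=C/C[C@](C)(/C=C/C[C@@H](C)O[Si](C)(C)C(C)(C)C)C/C=C(CO[Si](c1ccccc1)(c1ccccc1)C(C)(C)C)\CCCO[Si](C)(C)C(C)(C)C | intermediate
22 | (4E,7S,8E,11R)-4-{[(tert-butyldiphenylsilyl)oxy]methyl}-7-methyl-7-[(2E)-4-methylpenta-2,4-dien-1-yl]dodeca-4,8-diene-1,11-diol | C=C(C)/C=C/C[C@](C)(/C=C/C[C@@H](C)O)C/C=C(CO[Si](c1ccccc1)(c1ccccc1)C(C)(C)C)\CCCO | intermediate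
23 | (4E,7S,8E)-4-{[(tert-butyldiphenylsilyl)oxy]methyl}-7-methyl-7-[(2E)-4-methylpenta-2,4-dien-1-yl]-11-oxododeca-4,8-dienal (seco C5 ketone C6 aldehyde) | C=C(C)/C=C/C[C@](C)(/C=C/CC(C)=O)C/C=C(CO[Si](c1ccccc1)(c1ccccc1)C(C)(C)C)\CCC=O | intermediate
24 | cyclic titanium 1,2-diolate (pinacolate) across C5–C6, diastereomer mixture, not isolated | C=C(C)/C=C/C[C@]1(C)/C=C/CC2(C)O[Ti](Cl)(Cl)OC2CC/C(CO[Si](c3ccccc3)(c3ccccc3)C(C)(C)C)=C\C1 | intermediate
25 | (1S,2E,5E,9E)-9-{[(tert-butyldiphenylsilyl)oxy]methyl}-1,5-dimethyl-1-[(2E)-4-methylpenta-2,4-dien-1-yl]cycloundeca-2,5,9-triene | C=C(C)/C=C/C[C@]1(C)/C=C/C/C(C)=C/CC/C(CO[Si](c2ccccc2)(c2ccccc2)C(C)(C)C)=C\C1 | intermediate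
26 | C4 alcohol of 25, both C4 epimers | C=C(C)/C=C/C[C@]1(C)/C=C/C(O)/C(C)=C/CC/C(CO[Si](c2ccccc2)(c2ccccc2)C(C)(C)C)=C\C1 | intermediate
27 | C4 ketone of 25 (cross-conjugated dienone) | C=C(C)/C=C/C[C@]1(C)/C=C/C(=O)/C(C)=C/CC/C(CO[Si](c2ccccc2)(c2ccccc2)C(C)(C)C)=C\C1 | intermediate
28 | (1S,4S) C4 alcohol of 25 | C=C(C)/C=C/C[C@]1(C)/C=C/[C@H](O)/C(C)=C/CC/C(CO[Si](c2ccccc2)(c2ccccc2)C(C)(C)C)=C\C1 | intermediate
29 | 4S epoxy alcohol: 5,6-epoxide of 28, oxirane as in the target, C4 epimeric to the target | C=C(C)/C=C/C[C@]1(C)/C=C/[C@H](O)[C@]2(C)O[C@H]2CC/C(CO[Si](c3ccccc3)(c3ccccc3)C(C)(C)C)=C\C1 | intermediate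
30 | 3-methylbut-2-enoic acid | CC(C)=CC(=O)O | starting material
31 | O-tert-butyldiphenylsilyl derivative of the target | C=C(C)/C=C/C[C@]1(C)/C=C/[C@@H](OC(=O)C=C(C)C)[C@]2(C)O[C@H]2CC/C(CO[Si](c3ccccc3)(c3ccccc3)C(C)(C)C)=C\C1 | intermediate
32 | target | C=C(C)/C=C/C[C@]1(C)/C=C/[C@@H](OC(=O)C=C(C)C)[C@]2(C)O[C@H]2CC/C(CO)=C\C1 | target

**Step count and risks**

Total step count: 22. Longest linear sequence: 20 steps (steps 1, 2, 4 to 9 and 11 to 22, from compound 1).

Steps most likely to fail:

1. Step 16 (McMurry macrocyclization). What may go wrong: intermolecular coupling to oligomers, poor control of the geometry of the new trisubstituted alkene, and migration of C2=C3 into conjugation with the ketone before the carbonyls couple. Fallback: the coupling is split into a pinacol closure and a stereospecific deoxygenation. Setting out from 23, SmI2 in THF at −78 °C under high dilution would give the cyclic 5,6-diol F1. The diastereomers whose C4 and C7 lie anti when the two hydroxyls are syn (shown for one of them) are separated and carried on. 1,1'-Thiocarbonyldiimidazole in toluene at 80 °C would convert them into the cyclic thionocarbonate F2. Corey–Winter syn elimination with 1,3-dimethyl-2-phenyl-1,3,2-diazaphospholidine at 40 °C would then give only the E alkene, and the route is rejoined at 25.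

2. Step 17 (allylic oxidation at C4). What may go wrong: loss of site selectivity through a competing ene reaction at the allylic positions of C9=C10, addition of the selenium reagent to the side-chain diene, or allylic transposition. Fallback: the ene/sigmatropic mechanism is replaced by hydrogen-atom abstraction. Setting out from 25, the CrO3·3,5-dimethylpyrazole complex in CH2Cl2 at −20 °C would abstract the weakest, doubly allylic C4–H and deliver the dienone directly, so the route is rejoined at 27 and step 18 is skipped (no new compound, F0).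

3. Step 21 (Mitsunobu inversion). What may go wrong: slow substitution at a carbinol flanked by the fully substituted epoxide carbon, leading to retention through an acyloxyphosphonium pathway, elimination or allylic shift. Fallback: inversion by oxidation and reagent-controlled reduction followed by ordinary acylation. Setting out from 29, Dess–Martin periodinane with NaHCO3 would give the epoxy enone F3. Reduction with (S)-2-methyl-CBS-oxazaborolidine and catecholborane, with the quaternary epoxide carbon as the large group, would give the 4R epoxy alcohol F4. Acylation with 3-methylbut-2-enoyl chloride, pyridine and DMAP in CH2Cl2 would then rejoin the route at 31.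

**Further compounds**

F1 | step 16 | cyclic 5,6-diol from pinacol closure of 23 (one of the two usable diastereomers) | C=C(C)/C=C/C[C@]1(C)/C=C/C[C@](C)(O)[C@@H](O)CC/C(CO[Si](c2ccccc2)(c2ccccc2)C(C)(C)C)=C\C1
F2 | step 16 | cyclic 5,6-thionocarbonate of F1 | C=C(C)/C=C/C[C@]1(C)/C=C/C[C@]2(C)OC(=S)O[C@H]2CC/C(CO[Si](c3ccccc3)(c3ccccc3)C(C)(C)C)=C\C1
F0 | step 17 | none | none
F3 | step 21 | 5,6-epoxy-2-en-4-one from oxidation of 29 | C=C(C)/C=C/C[C@]1(C)/C=C/C(=O)[C@]2(C)O[C@H]2CC/C(CO[Si](c3ccccc3)(c3ccccc3)C(C)(C)C)=C\C1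
F4 | step 21 | 4R epoxy alcohol (C4 epimer of 29) | C=C(C)/C=C/C[C@]1(C)/C=C/[C@@H](O)[C@]2(C)O[C@H]2CC/C(CO[Si](c3ccccc3)(c3ccccc3)C(C)(C)C)=C\C1
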